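**Retrosynthetic overview**
1. In drimane numbering (C4 = CMe2, C5/C10 = ring fusion, C8 = methyl-bearing alkene carbon, C9 bears the arylmethyl carbon C11) the target reads as (5S,9R,10S), a 9-epi-drim-7-ene with H-9 cis to the C10 methyl; sulfate, formyl group and free catechol are unmasked last on an arene brought in as a benzylic bromide.
2. C9–C11 is made by α′-alkylation of a bicyclic enone (C8 ketone, C6=C7) on the face opposite the axial C10 methyl, which gives the 9-epi centre; C7=C8 with its methyl then follows from 1,4-reduction, enol triflate and methyl cuprate.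
3. Rings A and B are closed together in one intramolecular Diels–Alder reaction of an acyclic (E)-2-methyl-trienal that forms C3–C4 and C5–C10; the arene ring is attached afterwards.
4. Enabling feature: ring A (C1–C5, C10) is a cyclohexane in which the unit C10–C1–C2–C3 and the unit C4–C5 are joined by exactly these two bonds, and C5–C10 is the fusion bond shared with ring B, so the C6–C9 chain of ring B is the tether. One C4 methyl is carried as CHO (activator, later reduced to CH3), the C10 methyl is the Z-methyl of the diene, and C8 carries a removable (R)-benzyloxy group that fixes the absolute configuration.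
5. The trienal comes from (R)-1,2-epoxy-5-hexene by acetylide opening, oxidative cleavage/Wittig olefination and carboalumination/vinylation.

Key step: step 8

Remark: the target is drawn as the free aryl hydrogen sulfate; it is carried as its sodium salt and protonated only in the last operation, because such acids are hydrolytically labile.

**Route**

Step 1
Reactants: 1 (R)-2-(but-3-en-1-yl)oxirane
Product: 2 (R)-oct-7-en-1-yn-4-ol
Conditions: LiC≡CH·H2NCH2CH2NH2, DMSO, 0 °C to rt; then H2O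
Reagents that add atoms: lithium acetylide (as its ethylenediamine complex), [Li]C#C
Why: SN2 opening of the terminal epoxide at its CH2 carbon by the acetylide leaves the (R)-carbinol centre untouched.

Step 2
Reactants: 2 (R)-oct-7-en-1-yn-4-ol
Product: 3 (R)-4-(benzyloxy)oct-7-en-1-yne
Conditions: NaH, BnBr, Bu4NI (cat.), THF, 0 °C to rt
Reagents that add atoms: benzyl bromide, BrCc1ccccc1
Why: Williamson etherification of the secondary alkoxide; benzyl is chosen because it is lost without an extra step in the hydrogenation of step 10.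

Step 3
Reactants: 3 (R)-4-(benzyloxy)oct-7-en-1-yne
Product: 4 (R)-4-(benzyloxy)hept-6-ynal
Conditions: OsO4 (cat.), NaIO4, 2,6-lutidine, dioxane/H2O, rt
Reagents that add atoms: sodium periodate (oxygen source, relayed by OsO4), [Na+].[O-]I(=O)(=O)=O
Why: Lemieux–Johnson cleavage, in which OsO4 dihydroxylates the terminal alkene much faster than the alkyne and periodate cleaves the diol to the aldehyde.

Step 4
Reactants: 4 (R)-4-(benzyloxy)hept-6-ynal
Product: 5 ethyl (2E,6R)-6-(benzyloxy)-2-methylnon-2-en-8-ynoate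
Conditions: Ph3P=C(CH3)CO2Et, CH2Cl2, rt
Reagents that add atoms: ethyl 2-(triphenylphosphoranylidene)propanoate, CCOC(=O)C(C)=P(c1ccccc1)(c1ccccc1)c1ccccc1
Why: Wittig olefination with a stabilised α-methyl ylide should give the (E)-trisubstituted enoate.

Step 5
Reactants: 5 ethyl (2E,6R)-6-(benzyloxy)-2-methylnon-2-en-8-ynoate
Product: 6 (2E,6R)-6-(benzyloxy)-2-methylnon-2-en-8-yn-1-ol
Conditions: i-Bu2AlH, CH2Cl2, −78 °C; aq. potassium sodium tartrate
Reagents that add atoms: none
Why: 1,2-reduction of the enoate by the aluminium hydride gives the allylic alcohol, which keeps the later dienophile at an oxidation level that tolerates Me3Al.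

Step 6
Reactants: 6 (2E,6R)-6-(benzyloxy)-2-methylnon-2-en-8-yn-1-ol
Product: 8 (2E,6R,8E)-6-(benzyloxy)-2,8-dimethylundeca-2,8,10-trien-1-ol, via alkenylalane 7 (not isolated)
Conditions: Me3Al, Cp2ZrCl2 (cat.), CH2Cl2, 0 °C to rt; then CH2=CHBr, Pd(PPh3)4 (cat.), ZnCl2 (cat.), THF, rt; aq. NaHCO3/potassium sodium tartrate
Reagents that add atoms: trimethylaluminium, C[Al](C)C; vinyl bromide, C=CBr
Why: Negishi zirconium-catalysed syn-carboalumination puts CH3 on the internal alkyne carbon and Al on the terminus, and the Pd-catalysed coupling with vinyl bromide proceeds with retention, so the diene carries its methyl cis to the vinyl group (the future C10 methyl).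

Step 7
Reactants: 8 (2E,6R,8E)-6-(benzyloxy)-2,8-dimethylundeca-2,8,10-trien-1-ol
Product: 9 (2E,6R,8E)-6-(benzyloxy)-2,8-dimethylundeca-2,8,10-trienal
Conditions: MnO2, CH2Cl2, rt
Reagents that add atoms: none
Why: MnO2 oxidises only the allylic alcohol and should leave the diene and the E geometry of the enal intact.

Step 8
Reactants: 9 (2E,6R,8E)-6-(benzyloxy)-2,8-dimethylundeca-2,8,10-trienal
Product: 10 (1R,4aS,6R,8aR)-6-(benzyloxy)-1,4a-dimethyl-1,2,4a,5,6,7,8,8a-octahydronaphthalene-1-carbaldehyde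
Conditions: Me2AlCl, CH2Cl2 (0.01 mol/L), −78 to −20 °C; dilute aq. HCl
Reagents that add atoms: none
Why: Me2AlCl binds the formyl oxygen and the (E)-2-methylenal (C4=C5) adds suprafacially to the tethered diene C10=C1–C2=C3 in a concerted, asynchronous type 1 intramolecular Diels–Alder reaction that forms C5–C10 and C3–C4 together; the closest precedent is the Lewis-acid-promoted intramolecular Diels–Alder reaction of (E)-2-methyl-2,7,9-trienals to trans-decalins with a quaternary C(CH3)(CHO) carbon. Ring A is the cyclohexene made by the [4+2] addition itself (C1=C2 remains), and ring B closes at the same time because its four-carbon chain C6–C9 is the tether, folded as a chair between C5 and C10. C4 follows from the E geometry of the enal (CHO cis to H-5) and is erased in step 9, while the trans relation of H-5 and the C10 methyl comes from the formyl-endo transition state with the tether anti. The absolute sense at C5 and C10 is set by the (R)-benzyloxy group on C8, which should sit equatorial in the chair tether because the axial position is 1,3-diaxial to the Z-methyl of the diene. The step needs endo (trans-fusion) and diastereofacial selectivity; the Lewis acid is expected to secure the first and the C8 substituent together with the Z-methyl the second, and the four-atom tether leaves no other regiochemistry open.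

Step 9
Reactants: 10 (1R,4aS,6R,8aR)-6-(benzyloxy)-1,4a-dimethyl-1,2,4a,5,6,7,8,8a-octahydronaphthalene-1-carbaldehyde
Product: 12 (4aS,6R,8aS)-6-(benzyloxy)-1,1,4a-trimethyl-1,2,4a,5,6,7,8,8a-octahydronaphthalene, via hydrazone 11 (not isolated)
Conditions: N2H4·H2O, KOH, diethylene glycol, 130 °C then 200 °C
Reagents that add atoms: none
Why: Wolff–Kishner reduction (Huang–Minlon procedure) turns the neopentyl formyl group that activated the dienophile into the second C4 methyl and thereby removes the C4 stereocentre.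

Step 10
Reactants: 12 (4aS,6R,8aS)-6-(benzyloxy)-1,1,4a-trimethyl-1,2,4a,5,6,7,8,8a-octahydronaphthalene
Product: 13 (2R,4aS,8aR)-5,5,8a-trimethyldecahydronaphthalen-2-ol
Conditions: H2 (1 atm), Pd/C, EtOH/EtOAc, rt
Reagents that add atoms: none
Why: Heterogeneous hydrogenation saturates the only C=C bond (C1=C2) and hydrogenolyses the benzyl ether in the same operation.

Step 11
Reactants: 13 (2R,4aS,8aR)-5,5,8a-trimethyldecahydronaphthalen-2-ol
Product: 15 (4aS,8aR)-5,5,8a-trimethyl-4a,5,6,7,8,8a-hexahydronaphthalen-2(1H)-one, via ketone 14 (not isolated)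
Conditions: 2-iodoxybenzoic acid (excess), DMSO, rt then 80 °C
Reagents that add atoms: none
Why: 2-Iodoxybenzoic acid oxidises the alcohol to the ketone and then dehydrogenates it to the enone; only C6–C7 can become the double bond because C10 is quaternary.

Step 12
Reactants: 16 2,4,5-trihydroxybenzaldehyde
Product: 17 4,5-bis(allyloxy)-2-hydroxybenzaldehyde
Conditions: allyl bromide (2 equiv), K2CO3, DMF, rt
Reagents that add atoms: allyl bromide, C=CCBr
Why: Williamson allylation should take the two non-chelated phenols, since the 2-OH hydrogen-bonded to the formyl group is the least nucleophilic.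

Step 13
Reactants: 17 4,5-bis(allyloxy)-2-hydroxybenzaldehyde
Product: 18 4,5-bis(allyloxy)-2-(methoxymethoxy)benzaldehyde
Conditions: CH3OCH2Cl, i-Pr2NEt, CH2Cl2, 0 °C to rt
Reagents that add atoms: chloromethyl methyl ether, COCCl
Why: Acetal protection of the remaining phenol, orthogonal to the allyl ethers and stable to enolates, hydride and cuprate.

Step 14
Reactants: 18 4,5-bis(allyloxy)-2-(methoxymethoxy)benzaldehyde
Product: 19 [4,5-bis(allyloxy)-2-(methoxymethoxy)phenyl]methanol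
Conditions: NaBH4, MeOH, 0 °C
Reagents that add atoms: none
Why: Borohydride reduction of the aryl aldehyde to the benzylic alcohol.

Step 15
Reactants: 19 [4,5-bis(allyloxy)-2-(methoxymethoxy)phenyl]methanol
Product: 20 1,2-bis(allyloxy)-4-(bromomethyl)-5-(methoxymethoxy)benzene
Conditions: CBr4, PPh3, CH2Cl2, −20 °C; used without storage
Reagents that add atoms: tetrabromomethane, BrC(Br)(Br)Br
Why: Appel bromination under neutral conditions gives the electron-rich benzylic bromide without touching the acetal or the allyl ethers.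

Step 16
Reactants: 15 (4aS,8aR)-5,5,8a-trimethyl-4a,5,6,7,8,8a-hexahydronaphthalen-2(1H)-one; 20 1,2-bis(allyloxy)-4-(bromomethyl)-5-(methoxymethoxy)benzene
Product: 22 (1S,4aS,8aS)-1-[4,5-bis(allyloxy)-2-(methoxymethoxy)benzyl]-5,5,8a-trimethyl-4a,5,6,7,8,8a-hexahydronaphthalen-2(1H)-one, via lithium dienolate 21 (not isolated)
Conditions: LiN(i-Pr)2, THF, −78 °C; then 20, DMPU, −78 to −30 °C
Reagents that add atoms: none
Why: Kinetic α′-deprotonation of the enone gives the cross-conjugated dienolate at C9 (the C7 side is blocked as the alkene), and its SN2 alkylation should occur on the face opposite the axial C10 methyl, which sets C9 with the arylmethyl group trans to that methyl.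

Step 17
Reactants: 22 (1S,4aS,8aS)-1-[4,5-bis(allyloxy)-2-(methoxymethoxy)benzyl]-5,5,8a-trimethyl-4a,5,6,7,8,8a-hexahydronaphthalen-2(1H)-one
Product: 24 (1S,4aS,8aS)-1-[4,5-bis(allyloxy)-2-(methoxymethoxy)benzyl]-5,5,8a-trimethyl-1,4,4a,5,6,7,8,8a-octahydronaphthalen-2-yl trifluoromethanesulfonate, via lithium enolate 23 (not isolated)
Conditions: Li[BH(s-Bu)3], THF, −78 °C; then PhNTf2, −78 to 0 °C
Reagents that add atoms: N-phenylbis(trifluoromethanesulfonimide), FC(F)(F)S(=O)(=O)N(c1ccccc1)S(=O)(=O)C(F)(F)F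
Why: The hindered borohydride adds hydride 1,4 to the β-unsubstituted enone and the regiodefined enolate is trapped on oxygen, which fixes the double bond at C7=C8 and leaves C9 untouched.

Step 18
Reactants: 24 (1S,4aS,8aS)-1-[4,5-bis(allyloxy)-2-(methoxymethoxy)benzyl]-5,5,8a-trimethyl-1,4,4a,5,6,7,8,8a-octahydronaphthalen-2-yl trifluoromethanesulfonate
Product: 25 1,2-bis(allyloxy)-5-(methoxymethoxy)-4-{[(1R,4aS,8aS)-2,5,5,8a-tetramethyl-1,4,4a,5,6,7,8,8a-octahydronaphthalen-1-yl]methyl}benzene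
Conditions: Me2CuLi, Et2O/THF, −20 to 0 °C
Reagents that add atoms: lithium dimethylcuprate, [Li+].C[Cu-]C
Why: Cuprate coupling of the enol triflate replaces OTf by CH3 without moving the alkene, which completes the C8-methyl C7=C8 unit.

Step 19
Reactants: 25 1,2-bis(allyloxy)-5-(methoxymethoxy)-4-{[(1R,4aS,8aS)-2,5,5,8a-tetramethyl-1,4,4a,5,6,7,8,8a-octahydronaphthalen-1-yl]methyl}benzene
Product: 26 4,5-bis(allyloxy)-2-{[(1R,4aS,8aS)-2,5,5,8a-tetramethyl-1,4,4a,5,6,7,8,8a-octahydronaphthalen-1-yl]methyl}phenol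
Conditions: ZnBr2, n-PrSH, CH2Cl2, 0 °C
Reagents that add atoms: none
Why: Lewis acid/thiol cleavage of the aryl methoxymethyl ether works without protic acid, so the allyl ethers survive and the phenol should not cyclise onto the trisubstituted alkene.

Step 20
Reactants: 26 4,5-bis(allyloxy)-2-{[(1R,4aS,8aS)-2,5,5,8a-tetramethyl-1,4,4a,5,6,7,8,8a-octahydronaphthalen-1-yl]methyl}phenol
Product: 27 5,6-bis(allyloxy)-2-hydroxy-3-{[(1R,4aS,8aS)-2,5,5,8a-tetramethyl-1,4,4a,5,6,7,8,8a-octahydronaphthalen-1-yl]methyl}benzaldehyde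
Conditions: MgCl2, Et3N, paraformaldehyde, MeCN, 80 °C
Reagents that add atoms: paraformaldehyde (formaldehyde), C=O
Why: Magnesium-mediated ortho-formylation (Casnati–Skattebøl) delivers formaldehyde only ortho to the phenoxide, and the single free ortho carbon is the one between the OH and O-allyl groups.

Step 21
Reactants: 27 5,6-bis(allyloxy)-2-hydroxy-3-{[(1R,4aS,8aS)-2,5,5,8a-tetramethyl-1,4,4a,5,6,7,8,8a-octahydronaphthalen-1-yl]methyl}benzaldehyde
Product: 28 sodium 3,4-bis(allyloxy)-2-formyl-6-{[(1R,4aS,8aS)-2,5,5,8a-tetramethyl-1,4,4a,5,6,7,8,8a-octahydronaphthalen-1-yl]methyl}phenyl sulfate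
Conditions: SO3·pyridine (excess), pyridine, 50 °C; then aq. NaHCO3
Reagents that add atoms: sulfur trioxide–pyridine complex, O=S(=O)([O-])[n+]1ccccc1; sodium hydrogen carbonate, [Na+].OC([O-])=O
Why: O-Sulfation of the only free phenol with the SO3 amine complex, isolated as the base-stable sodium salt.

Step 22
Reactants: 28 sodium 3,4-bis(allyloxy)-2-formyl-6-{[(1R,4aS,8aS)-2,5,5,8a-tetramethyl-1,4,4a,5,6,7,8,8a-octahydronaphthalen-1-yl]methyl}phenyl sulfate
Product: 30 2-formyl-3,4-dihydroxy-6-{[(1R,4aS,8aS)-2,5,5,8a-tetramethyl-1,4,4a,5,6,7,8,8a-octahydronaphthalen-1-yl]methyl}phenyl hydrogen sulfate, via sodium salt 29 (not isolated)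
Conditions: Pd(PPh3)4 (cat.), p-TolSO2H, THF/MeOH (degassed), rt; then dilute aq. HCl (1 equiv), 0 °C
Reagents that add atoms: none
Why: Tsuji–Trost allyl transfer from the two aryl allyl ethers to the sulfinic acid frees the catechol under near-neutral conditions that the sulfate, the aldehyde and the trisubstituted alkene should tolerate, and protonation gives the hydrogen sulfate as drawn.

**Compound list**
1 | (R)-2-(but-3-en-1-yl)oxirane | C=CCC[C@@H]1CO1 | starting material
2 | (R)-oct-7-en-1-yn-4-ol | C#CC[C@H](O)CCC=C | intermediate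
3 | (R)-4-(benzyloxy)oct-7-en-1-yne | C#CC[C@H](OCc1ccccc1)CCC=C | intermediate
4 | (R)-4-(benzyloxy)hept-6-ynal | C#CC[C@H](OCc1ccccc1)CCC=O | intermediate
5 | ethyl (2E,6R)-6-(benzyloxy)-2-methylnon-2-en-8-ynoate | C#CC[C@H](OCc1ccccc1)CC/C=C(\C)C(=O)OCC | intermediate
6 | (2E,6R)-6-(benzyloxy)-2-methylnon-2-en-8-yn-1-ol | C#CC[C@H](OCc1ccccc1)CC/C=C(\C)CO | intermediate
7 | dimethyl{(1E,4R,7E)-4-(benzyloxy)-9-[(dimethylalumanyl)oxy]-2,8-dimethylnona-1,7-dien-1-yl}alumane | C[Al](C)/C=C(\C)C[C@H](OCc1ccccc1)CC/C=C(\C)CO[Al](C)C | intermediate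
8 | (2E,6R,8E)-6-(benzyloxy)-2,8-dimethylundeca-2,8,10-trien-1-ol | C=C/C=C(\C)C[C@H](OCc1ccccc1)CC/C=C(\C)CO | intermediate
9 | (2E,6R,8E)-6-(benzyloxy)-2,8-dimethylundeca-2,8,10-trienal | C=C/C=C(\C)C[C@H](OCc1ccccc1)CC/C=C(\C)C=O | intermediate
10 | (1R,4aS,6R,8aR)-6-(benzyloxy)-1,4a-dimethyl-1,2,4a,5,6,7,8,8a-octahydronaphthalene-1-carbaldehyde (trans-fused; CHO and benzyloxy on the face opposite the 4a-methyl) | [C@@H]1(OCc3ccccc3)CC[C@H]2[C@](C)(C=O)CC=C[C@]2(C)C1 | intermediate
11 | hydrazone of aldehyde 10 | [C@@H]1(OCc3ccccc3)CC[C@H]2[C@](C)(C=NN)CC=C[C@]2(C)C1 | intermediate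
12 | (4aS,6R,8aS)-6-(benzyloxy)-1,1,4a-trimethyl-1,2,4a,5,6,7,8,8a-octahydronaphthalene | [C@@H]1(OCc3ccccc3)CC[C@H]2C(C)(C)CC=C[C@]2(C)C1 | intermediate
13 | (2R,4aS,8aR)-5,5,8a-trimethyldecahydronaphthalen-2-ol | O[C@@H]1CC[C@H]2C(C)(C)CCC[C@]2(C)C1 | intermediate
14 | (4aS,8aR)-5,5,8a-trimethyloctahydronaphthalen-2(1H)-one | O=C1CC[C@H]2C(C)(C)CCC[C@]2(C)C1 | intermediate
15 | (4aS,8aR)-5,5,8a-trimethyl-4a,5,6,7,8,8a-hexahydronaphthalen-2(1H)-one | O=C1C=C[C@H]2C(C)(C)CCC[C@]2(C)C1 | intermediate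
16 | 2,4,5-trihydroxybenzaldehyde | O=Cc1cc(O)c(O)cc1O | starting material
17 | 4,5-bis(allyloxy)-2-hydroxybenzaldehyde | O=Cc1cc(OCC=C)c(OCC=C)cc1O | intermediate
18 | 4,5-bis(allyloxy)-2-(methoxymethoxy)benzaldehyde | O=Cc1cc(OCC=C)c(OCC=C)cc1OCOC | intermediate
19 | [4,5-bis(allyloxy)-2-(methoxymethoxy)phenyl]methanol | OCc1cc(OCC=C)c(OCC=C)cc1OCOC | intermediate
20 | 1,2-bis(allyloxy)-4-(bromomethyl)-5-(methoxymethoxy)benzene | BrCc1cc(OCC=C)c(OCC=C)cc1OCOC | intermediate
21 | lithium (4aS,8aS)-5,5,8a-trimethyl-4a,5,6,7,8,8a-hexahydronaphthalen-2-olate | [Li]OC=1C=C[C@H]2C(C)(C)CCC[C@]2(C)C=1 | intermediate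
22 | (1S,4aS,8aS)-1-[4,5-bis(allyloxy)-2-(methoxymethoxy)benzyl]-5,5,8a-trimethyl-4a,5,6,7,8,8a-hexahydronaphthalen-2(1H)-one (arylmethyl trans to the 8a-methyl) | O=C1C=C[C@H]2C(C)(C)CCC[C@]2(C)[C@@H]1Cc1cc(OCC=C)c(OCC=C)cc1OCOC | intermediate
23 | lithium (1S,4aS,8aS)-1-[4,5-bis(allyloxy)-2-(methoxymethoxy)benzyl]-5,5,8a-trimethyl-1,4,4a,5,6,7,8,8a-octahydronaphthalen-2-olate | [Li]OC1=CC[C@H]2C(C)(C)CCC[C@]2(C)[C@@H]1Cc1cc(OCC=C)c(OCC=C)cc1OCOC | intermediate
24 | (1S,4aS,8aS)-1-[4,5-bis(allyloxy)-2-(methoxymethoxy)benzyl]-5,5,8a-trimethyl-1,4,4a,5,6,7,8,8a-octahydronaphthalen-2-yl trifluoromethanesulfonate | FC(F)(F)S(=O)(=O)OC1=CC[C@H]2C(C)(C)CCC[C@]2(C)[C@@H]1Cc1cc(OCC=C)c(OCC=C)cc1OCOC | intermediate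
25 | 1,2-bis(allyloxy)-5-(methoxymethoxy)-4-{[(1R,4aS,8aS)-2,5,5,8a-tetramethyl-1,4,4a,5,6,7,8,8a-octahydronaphthalen-1-yl]methyl}benzene | CC1=CC[C@H]2C(C)(C)CCC[C@]2(C)[C@@H]1Cc1cc(OCC=C)c(OCC=C)cc1OCOC | intermediate
26 | 4,5-bis(allyloxy)-2-{[(1R,4aS,8aS)-2,5,5,8a-tetramethyl-1,4,4a,5,6,7,8,8a-octahydronaphthalen-1-yl]methyl}phenol | CC1=CC[C@H]2C(C)(C)CCC[C@]2(C)[C@@H]1Cc1cc(OCC=C)c(OCC=C)cc1O | intermediate
27 | 5,6-bis(allyloxy)-2-hydroxy-3-{[(1R,4aS,8aS)-2,5,5,8a-tetramethyl-1,4,4a,5,6,7,8,8a-octahydronaphthalen-1-yl]methyl}benzaldehyde | CC1=CC[C@H]2C(C)(C)CCC[C@]2(C)[C@@H]1Cc1cc(OCC=C)c(OCC=C)c(C=O)c1O | intermediate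
28 | sodium 3,4-bis(allyloxy)-2-formyl-6-{[(1R,4aS,8aS)-2,5,5,8a-tetramethyl-1,4,4a,5,6,7,8,8a-octahydronaphthalen-1-yl]methyl}phenyl sulfate | CC1=CC[C@H]2C(C)(C)CCC[C@]2(C)[C@@H]1Cc1cc(OCC=C)c(OCC=C)c(C=O)c1OS(=O)(=O)[O-].[Na+] | intermediate
29 | sodium 2-formyl-3,4-dihydroxy-6-{[(1R,4aS,8aS)-2,5,5,8a-tetramethyl-1,4,4a,5,6,7,8,8a-octahydronaphthalen-1-yl]methyl}phenyl sulfate | CC1=CC[C@H]2C(C)(C)CCC[C@]2(C)[C@@H]1Cc1cc(O)c(O)c(C=O)c1OS(=O)(=O)[O-].[Na+] | intermediate
30 | 2-formyl-3,4-dihydroxy-6-{[(1R,4aS,8aS)-2,5,5,8a-tetramethyl-1,4,4a,5,6,7,8,8a-octahydronaphthalen-1-yl]methyl}phenyl hydrogen sulfate | CC1=CC[C@H]2C(C)(C)CCC[C@]2(C)[C@@H]1Cc1cc(O)c(O)c(C=O)c1OS(=O)(=O)O | target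

**Step count and risks**
Total step count: 22. Longest linear sequence: 18 steps (steps 1 to 11 and 16 to 22); steps 12 to 15 prepare the arene fragment.

Steps most likely to fail:

Step 8. Bond formation at the fully substituted diene terminus may be slow, so that Lewis-acid-induced oligomerisation of the diene competes, or the formyl-endo preference may erode and give cis-fused material. The fallback sets out from trienal 9 and activates the dienophile as a cation instead. Acetalisation with 1,2-bis(trimethylsilyloxy)ethane and catalytic Me3SiOTf (CH2Cl2, −78 °C) would give 2-[(2E,6R,8E)-6-(benzyloxy)-8-methylundeca-2,8,10-trien-2-yl]-1,3-dioxolane F1. More Me3SiOTf opens the dioxolane to an O-alkylated allyl cation, which should undergo the ionic intramolecular Diels–Alder reaction at low temperature to 2-[(1R,4aS,6R,8aR)-6-(benzyloxy)-1,4a-dimethyl-1,2,4a,5,6,7,8,8a-octahydronaphthalen-1-yl]-1,3-dioxolane F2. Mild hydrolysis (aq. oxalic acid, THF) returns to the route at aldehyde 10.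

Step 16. Proton transfer between product and enolate (epimerisation at C9, dialkylation), O-alkylation, or premature ionisation of the electron-rich benzylic bromide may take over. The fallback sets out from enone 15 and replaces the basic SN2 alkylation by a Lewis-acid-mediated SN1 alkylation of a neutral enol ether. Dienolate 21 is silylated with Me3SiCl to trimethyl{[(4aS,8aS)-5,5,8a-trimethyl-4a,5,6,7,8,8a-hexahydronaphthalen-2-yl]oxy}silane F3. This is alkylated at C9 by the benzylic cation generated from bromide 20 with catalytic ZnBr2 (CH2Cl2, −40 °C), again on the face opposite the C10 methyl, and the route is rejoined at 22.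

Step 21. Sulfation of the hindered, hydrogen-bonded phenol may stay incomplete, and the sulfate monoester may be lost during deallylation and acidification. The fallback sets out from 27 and carries the sulfate as a protected diester. 2,2,2-Trichloroethyl chlorosulfate (Et3N, 4-(dimethylamino)pyridine cat., THF, 0 °C) would give 3,4-bis(allyloxy)-2-formyl-6-{[(1R,4aS,8aS)-2,5,5,8a-tetramethyl-1,4,4a,5,6,7,8,8a-octahydronaphthalen-1-yl]methyl}phenyl 2,2,2-trichloroethyl sulfate F4. Pd(PPh3)4/p-TolSO2H then removes the allyl groups to give 2-formyl-3,4-dihydroxy-6-{[(1R,4aS,8aS)-2,5,5,8a-tetramethyl-1,4,4a,5,6,7,8,8a-octahydronaphthalen-1-yl]methyl}phenyl 2,2,2-trichloroethyl sulfate F5. Zinc dust and HCO2NH4 in MeOH cleave the trichloroethyl group to ammonium 2-formyl-3,4-dihydroxy-6-{[(1R,4aS,8aS)-2,5,5,8a-tetramethyl-1,4,4a,5,6,7,8,8a-octahydronaphthalen-1-yl]methyl}phenyl sulfate F6, and acidification with dilute HCl returns to the route at 30.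

Further compounds
F1 | step 8 | 2-[(2E,6R,8E)-6-(benzyloxy)-8-methylundeca-2,8,10-trien-2-yl]-1,3-dioxolane | C=C/C=C(\C)C[C@H](OCc1ccccc1)CC/C=C(\C)C1OCCO1
F2 | step 8 | 2-[(1R,4aS,6R,8aR)-6-(benzyloxy)-1,4a-dimethyl-1,2,4a,5,6,7,8,8a-octahydronaphthalen-1-yl]-1,3-dioxolane | [C@@H]1(OCc3ccccc3)CC[C@H]2[C@](C)(C4OCCO4)CC=C[C@]2(C)C1
F3 | step 16 | trimethyl{[(4aS,8aS)-5,5,8a-trimethyl-4a,5,6,7,8,8a-hexahydronaphthalen-2-yl]oxy}silane | C[Si](C)(C)OC=1C=C[C@H]2C(C)(C)CCC[C@]2(C)C=1
F4 | step 21 | 3,4-bis(allyloxy)-2-formyl-6-{[(1R,4aS,8aS)-2,5,5,8a-tetramethyl-1,4,4a,5,6,7,8,8a-octahydronaphthalen-1-yl]methyl}phenyl 2,2,2-trichloroethyl sulfate | CC1=CC[C@H]2C(C)(C)CCC[C@]2(C)[C@@H]1Cc1cc(OCC=C)c(OCC=C)c(C=O)c1OS(=O)(=O)OCC(Cl)(Cl)Cl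
F5 | step 21 | 2-formyl-3,4-dihydroxy-6-{[(1R,4aS,8aS)-2,5,5,8a-tetramethyl-1,4,4a,5,6,7,8,8a-octahydronaphthalen-1-yl]methyl}phenyl 2,2,2-trichloroethyl sulfate | CC1=CC[C@H]2C(C)(C)CCC[C@]2(C)[C@@H]1Cc1cc(O)c(O)c(C=O)c1OS(=O)(=O)OCC(Cl)(Cl)Cl
F6 | step 21 | ammonium 2-formyl-3,4-dihydroxy-6-{[(1R,4aS,8aS)-2,5,5,8a-tetramethyl-1,4,4a,5,6,7,8,8a-octahydronaphthalen-1-yl]methyl}phenyl sulfate | CC1=CC[C@H]2C(C)(C)CCC[C@]2(C)[C@@H]1Cc1cc(O)c(O)c(C=O)c1OS(=O)(=O)[O-].[NH4+]
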